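**Plan**
- Retrosynthesis: after unmasking (4′-O-benzyl, 7-O-silyl, CO2H traced back to CH2OSi), four bonds of ring A are cut together: C8–C8a, C7–C8, C5–C6 and C4a–C5. This leaves a 6-aryl-4-pyranone with a diazoacetyl group on C2 and an enantiopure 1-siloxyalkyne.
- Enabling feature: ring A is a resorcinol in which C6, the carbon carrying the stereogenic side chain, lies between the oxygenated C5 and C7, and its C4a–C8a edge is the C3=C2 bond of the pyranone. A pyranonylketene (supplying C8 and C5) and a siloxyalkyne (supplying C6 and C7) give exactly this pattern.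
- Forward order: the pyranone (ring C, already bearing ring B) is built first from an aryl 1,3-diketone and diethyl oxalate. Ring A is then annulated onto it in one photochemical–thermal cascade, the chain end is oxidised to the acid, and the phenols are freed last.
- Stereochemistry: the single (R) centre is set by a rhodium-catalysed enantioselective conjugate alkynylation of benzylidene Meldrum's acid. It passes through the annulation as the propargylic carbon of the alkyne, whose C–H bond is never broken.

Key step: step 11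

Assumption: the (S)-bisphosphine in step 6 is taken to give (R)-14; if correlation of acid 15 with material of known configuration shows the opposite sense, the (R)-ligand is used with no other change.

**Route**

Step 1
Reactants: 1 1-[4-(benzyloxy)phenyl]ethanone; 2 ethyl acetate
Product: 3 1-[4-(benzyloxy)phenyl]butane-1,3-dione
Conditions: NaH, EtOAc (excess), THF, 0 °C → reflux; aq. HCl work-up
Reagents that add atoms: none
Why: Crossed Claisen condensation of the ketone enolate with ethyl acetate is pulled to completion by deprotonation of the 1,3-diketone, and the benzyl ether is inert to base.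

Step 2
Reactants: 3 1-[4-(benzyloxy)phenyl]butane-1,3-dione; 4 diethyl oxalate
Product: 6 ethyl 6-[4-(benzyloxy)phenyl]-4-oxo-4H-pyran-2-carboxylate, via triketo ester 5 (not isolated)
Conditions: NaOEt (2.2 equiv), EtOH, 0 °C → rt; then HCl (4 M in dioxane), EtOH, 60 °C
Reagents that add atoms: none
Why: Claisen condensation under equilibrating conditions acylates the terminal methyl of the diketone (the only adduct that can rest as a doubly enolised salt), and acid then cyclodehydrates the 2,4,6-triketo ester to the 4-pyranone, the classical entry to 6-substituted 4-oxopyran-2-carboxylates.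

Step 3
Reactants: 6 ethyl 6-[4-(benzyloxy)phenyl]-4-oxo-4H-pyran-2-carboxylate
Product: 7 6-[4-(benzyloxy)phenyl]-4-oxo-4H-pyran-2-carboxylic acid
Conditions: LiOH·H2O (1.2 equiv), THF–H2O, 0 °C; then 1 M HCl to pH 2
Reagents that add atoms: lithium hydroxide, [Li+].[OH-]
Why: The ester on the electron-poor pyranone C2 should saponify at 0 °C faster than hydroxide opens the ring, and any ring-opened triketo acid recloses on acidification.

Step 4
Reactants: 7 6-[4-(benzyloxy)phenyl]-4-oxo-4H-pyran-2-carboxylic acid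
Product: 9 1-{6-[4-(benzyloxy)phenyl]-4-oxo-4H-pyran-2-yl}-2-diazoethanone, via mixed carbonic anhydride 8 (not isolated)
Conditions: i-BuOCOCl, N-methylmorpholine, THF, –15 °C; then CH2N2 (3 equiv), Et2O, –15 → 0 °C
Reagents that add atoms: diazomethane, C=[N+]=[N-] (isobutyl chloroformate, CC(C)COC(=O)Cl, adds atoms only to intermediate 8)
Why: Acylation of diazomethane by a mixed carbonic anhydride (Arndt–Eistert-type diazoketone synthesis) avoids chlorinating agents that would turn the pyranone carbonyl into a chloropyrylium salt, and the carbonate leaving group takes up the proton so no hydrogen halide is formed.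

Step 5
Reactants: 10 benzaldehyde; 11 Meldrum's acid (2,2-dimethyl-1,3-dioxane-4,6-dione)
Product: 12 5-benzylidene-2,2-dimethyl-1,3-dioxane-4,6-dione
Conditions: pyrrolidine (cat.), AcOH (cat.), toluene, rt
Reagents that add atoms: none
Why: Knoevenagel condensation of the highly acidic Meldrum's acid with a non-enolisable aldehyde.

Step 6
Reactants: 12 5-benzylidene-2,2-dimethyl-1,3-dioxane-4,6-dione; 13 ethynyltrimethylsilane
Product: 14 (R)-2,2-dimethyl-5-[1-phenyl-3-(trimethylsilyl)prop-2-yn-1-yl]-1,3-dioxane-4,6-dione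
Conditions: Rh(acac)(C2H4)2 (5 mol %), (S)-3,5-xylyl-MeO-BIPHEP (5.5 mol %), 1,4-dioxane–H2O, 12 °C
Reagents that add atoms: none
Why: Rhodium-catalysed enantioselective conjugate alkynylation is established for exactly this acceptor and alkyne; the chiral bisphosphine on the alkynylrhodium species selects the face of the benzylidene carbon and so sets the (R) centre, while the bulky silyl group suppresses alkyne dimerisation.

Step 7
Reactants: 14 (R)-2,2-dimethyl-5-[1-phenyl-3-(trimethylsilyl)prop-2-yn-1-yl]-1,3-dioxane-4,6-dione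
Product: 15 (R)-3-phenyl-5-(trimethylsilyl)pent-4-ynoic acid
Conditions: DMF–H2O (10:1), 100 °C
Reagents that add atoms: water, O
Why: Hydrolytic opening of the Meldrum's acid ring, loss of acetone and decarboxylation of the malonic acid give the acid, and the stereocentre is β to the carboxyl group and cannot enolise.

Step 8
Reactants: 15 (R)-3-phenyl-5-(trimethylsilyl)pent-4-ynoic acid
Product: 17 (S)-3-phenylpent-4-yn-1-ol, via silylated alkynol 16 (not isolated)
Conditions: LiAlH4, THF, 0 °C → rt; H2O quench, filter, concentrate; then K2CO3 (cat.), MeOH, rt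
Reagents that add atoms: none
Why: Hydride reduction of the acid leaves the silylalkyne untouched and catalytic methoxide then cleaves the C(sp)–Si bond (protodesilylation); the descriptor changes to (S) only because ethynyl ranks below phenyl, the spatial arrangement being unchanged.

Step 9
Reactants: 17 (S)-3-phenylpent-4-yn-1-ol
Product: 18 (S)-tert-butyldimethyl[(3-phenylpent-4-yn-1-yl)oxy]silane
Conditions: TBSCl, imidazole, CH2Cl2, rt
Reagents that add atoms: tert-butyldimethylsilyl chloride, CC(C)(C)[Si](C)(C)Cl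
Why: Standard silylation of a primary alcohol, with TBS chosen because it withstands organolithium and peroxide bases and can later be removed by acid without touching an aryl silyl ether.

Step 10
Reactants: 18 (S)-tert-butyldimethyl[(3-phenylpent-4-yn-1-yl)oxy]silane
Product: 21 (R)-tert-butyldimethyl({3-phenyl-5-[(triisopropylsilyl)oxy]pent-4-yn-1-yl}oxy)silane, via lithium acetylide 19 (not isolated), via lithium ynolate 20 (not isolated)
Conditions: n-BuLi (1.0 equiv), THF, –78 °C; t-BuOOLi (from t-BuOOH and LiHMDS), –78 → 0 °C; TIPSOTf, –78 °C; chromatography on Et3N-deactivated silica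
Reagents that add atoms: lithium tert-butyl peroxide, CC(C)(C)O[O-].[Li+]; triisopropylsilyl trifluoromethanesulfonate, CC(C)[Si](C(C)C)(C(C)C)OS(=O)(=O)C(F)(F)F
Why: Electrophilic oxygen transfer from the lithium peroxide to the acetylide gives the ynolate, which the bulky silyl triflate traps on oxygen (the standard preparation of 1-siloxyalkynes from terminal alkynes), and since only the acetylenic C–H is removed the propargylic centre is preserved.

Step 11
Reactants: 9 1-{6-[4-(benzyloxy)phenyl]-4-oxo-4H-pyran-2-yl}-2-diazoethanone; 21 (R)-tert-butyldimethyl({3-phenyl-5-[(triisopropylsilyl)oxy]pent-4-yn-1-yl}oxy)silane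
Product: 26 2-[4-(benzyloxy)phenyl]-6-[(1R)-3-(tert-butyldimethylsilyloxy)-1-phenylpropyl]-5-hydroxy-7-(triisopropylsilyloxy)-4H-chromen-4-one, via pyranonylketene 22 (not isolated), via siloxycyclobutenone 23 (not isolated), via dienylketene 24 (not isolated), via cyclohexadienone 25 (not isolated)
Conditions: 9 (1.3 equiv), hν (405–440 nm LED), ClCH2CH2Cl (degassed), rt; then 80 °C
Reagents that add atoms: none
Why: Light expels dinitrogen from 9 and Wolff rearrangement shifts pyranone C2 onto the former diazo carbon to give ketene 22, whose carbonyl carbon is attacked by the nucleophilic, alkyl-bearing carbon of the siloxyalkyne in a (2+2) cycloaddition; the 3-siloxycyclobutenone 23 then opens (4π) to dienylketene 24. Ring A is closed by 6π electrocyclisation of 24 onto pyranone C3 (six-membered carbocycle, C4a–C5 bond), and dienone 25 tautomerises to the chelated 5-phenol. The closest known reaction is the Danheiser benzannulation in its photochemical diazoketone form with 1-siloxyalkynes, which fuses resorcinol rings onto alkenes and heteroarenes; here the pyranone C2=C3 bond plays the part of the vinyl group, a partner of this class not yet tried. No stereocentre is created (C4 of 23 and C4a of 25 are transient) and the propargylic C–H bond is never broken, so the (R) centre is carried through. The one selectivity needed is the regiochemistry of the ketene–alkyne addition, which the oxygen-induced polarisation of the alkyne fixes so that the side chain lands on C6 between the C5 and C7 oxygens; closure can occur only at C3, the sole free carbon next to the ketene-bearing C2. Long-wavelength light is chosen so that only the diazo chromophore absorbs, sparing the pyranone and the flavone formed.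

Step 12
Reactants: 26 2-[4-(benzyloxy)phenyl]-6-[(1R)-3-(tert-butyldimethylsilyloxy)-1-phenylpropyl]-5-hydroxy-7-(triisopropylsilyloxy)-4H-chromen-4-one
Product: 27 2-[4-(benzyloxy)phenyl]-5-hydroxy-6-[(1R)-3-hydroxy-1-phenylpropyl]-7-(triisopropylsilyloxy)-4H-chromen-4-one
Conditions: camphorsulfonic acid (0.1 equiv), MeOH–CH2Cl2 (1:1), 0 °C
Reagents that add atoms: none
Why: Acid-catalysed methanolysis cleaves a primary alkyl TBS ether far faster than a hindered aryl TIPS ether, and the benzyl ether and the chelated phenol are inert.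

Step 13
Reactants: 27 2-[4-(benzyloxy)phenyl]-5-hydroxy-6-[(1R)-3-hydroxy-1-phenylpropyl]-7-(triisopropylsilyloxy)-4H-chromen-4-one
Product: 29 (3R)-3-{2-[4-(benzyloxy)phenyl]-5-hydroxy-4-oxo-7-(triisopropylsilyloxy)-4H-chromen-6-yl}-3-phenylpropanoic acid, via aldehyde 28 (not isolated)
Conditions: Dess–Martin periodinane (1.2 equiv), CH2Cl2, 0 °C → rt; then NaClO2, NaH2PO4, 2-methyl-2-butene, t-BuOH–H2O, rt
Reagents that add atoms: sodium chlorite, [Na+].[O-]Cl=O
Why: Dess–Martin then Pinnick oxidation take the primary alcohol to the acid through aldehyde 28 (free or resting as its lactol with the 5-hydroxyl); the only phenol present is hydrogen-bonded to C4=O with both ortho positions blocked, and the alkene scavenger removes hypochlorite before it can chlorinate C8.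

Step 14
Reactants: 29 (3R)-3-{2-[4-(benzyloxy)phenyl]-5-hydroxy-4-oxo-7-(triisopropylsilyloxy)-4H-chromen-6-yl}-3-phenylpropanoic acid
Product: 30 (3R)-3-{2-[4-(benzyloxy)phenyl]-5,7-dihydroxy-4-oxo-4H-chromen-6-yl}-3-phenylpropanoic acid
Conditions: TBAF (3 equiv), THF, 0 °C; cold dilute HCl work-up to pH 3–4
Reagents that add atoms: none
Why: Fluoride cleaves the aryl O–Si bond readily because phenoxide is a good leaving group on silicon, under conditions that leave the benzyl ether and the flavone untouched.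

Step 15
Reactants: 30 (3R)-3-{2-[4-(benzyloxy)phenyl]-5,7-dihydroxy-4-oxo-4H-chromen-6-yl}-3-phenylpropanoic acid
Product: 31 (3R)-3-[5,7-dihydroxy-2-(4-hydroxyphenyl)-4-oxo-4H-chromen-6-yl]-3-phenylpropanoic acid
Conditions: H2 (1 atm), Pd/C (10 %), EtOAc–MeOH, rt
Reagents that add atoms: none
Why: Hydrogenolysis of the benzyl aryl ether under neutral conditions avoids the strong acid that would lactonise the hydroxy acid or ionise the diarylmethine centre, and the flavone C2=C3 bond and the benzylic C–C bonds should not be reduced at ambient pressure.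

**Compound list**

1 | 1-[4-(benzyloxy)phenyl]ethanone | CC(=O)c1ccc(OCc2ccccc2)cc1 | starting material
2 | ethyl acetate | CCOC(C)=O | starting material
3 | 1-[4-(benzyloxy)phenyl]butane-1,3-dione | CC(=O)CC(=O)c1ccc(OCc2ccccc2)cc1 | intermediate
4 | diethyl oxalate | CCOC(=O)C(=O)OCC | starting material
5 | ethyl 6-[4-(benzyloxy)phenyl]-2,4,6-trioxohexanoate | CCOC(=O)C(=O)CC(=O)CC(=O)c1ccc(OCc2ccccc2)cc1 | intermediate (not isolated)
6 | ethyl 6-[4-(benzyloxy)phenyl]-4-oxo-4H-pyran-2-carboxylate | CCOC(=O)c1cc(=O)cc(-c2ccc(OCc3ccccc3)cc2)o1 | intermediate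
7 | 6-[4-(benzyloxy)phenyl]-4-oxo-4H-pyran-2-carboxylic acid | O=C(O)c1cc(=O)cc(-c2ccc(OCc3ccccc3)cc2)o1 | intermediate
8 | mixed anhydride of 7 with isobutyl hydrogen carbonate | CC(C)COC(=O)OC(=O)c1cc(=O)cc(-c2ccc(OCc3ccccc3)cc2)o1 | intermediate (not isolated)
9 | 1-{6-[4-(benzyloxy)phenyl]-4-oxo-4H-pyran-2-yl}-2-diazoethanone | [N-]=[N+]=CC(=O)c1cc(=O)cc(-c2ccc(OCc3ccccc3)cc2)o1 | intermediate
10 | benzaldehyde | O=Cc1ccccc1 | starting material
11 | Meldrum's acid (2,2-dimethyl-1,3-dioxane-4,6-dione) | CC1(C)OC(=O)CC(=O)O1 | starting material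
12 | 5-benzylidene-2,2-dimethyl-1,3-dioxane-4,6-dione | CC1(C)OC(=O)C(=Cc2ccccc2)C(=O)O1 | intermediate
13 | ethynyltrimethylsilane | C#C[Si](C)(C)C | starting material
14 | (R)-2,2-dimethyl-5-[1-phenyl-3-(trimethylsilyl)prop-2-yn-1-yl]-1,3-dioxane-4,6-dione | CC1(C)OC(=O)C([C@H](c2ccccc2)C#C[Si](C)(C)C)C(=O)O1 | intermediate
15 | (R)-3-phenyl-5-(trimethylsilyl)pent-4-ynoic acid | O=C(O)C[C@H](c1ccccc1)C#C[Si](C)(C)C | intermediate
16 | (R)-3-phenyl-5-(trimethylsilyl)pent-4-yn-1-ol | OCC[C@H](c1ccccc1)C#C[Si](C)(C)C | intermediate (not isolated)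
17 | (S)-3-phenylpent-4-yn-1-ol | OCC[C@H](c1ccccc1)C#C | intermediate
18 | (S)-tert-butyldimethyl[(3-phenylpent-4-yn-1-yl)oxy]silane | CC(C)(C)[Si](C)(C)OCC[C@H](c1ccccc1)C#C | intermediate
19 | lithium acetylide of 18 (C3 configuration unchanged) | CC(C)(C)[Si](C)(C)OCC[C@H](c1ccccc1)C#C[Li] | intermediate (not isolated)
20 | lithium ynolate from 19, lithium 5-(tert-butyldimethylsilyloxy)-3-phenylpent-1-yn-1-olate (C3 configuration unchanged) | CC(C)(C)[Si](C)(C)OCC[C@H](c1ccccc1)C#CO[Li] | intermediate (not isolated)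
21 | (R)-tert-butyldimethyl({3-phenyl-5-[(triisopropylsilyl)oxy]pent-4-yn-1-yl}oxy)silane | CC(C)(C)[Si](C)(C)OCC[C@H](c1ccccc1)C#CO[Si](C(C)C)(C(C)C)C(C)C | intermediate
22 | 2-{6-[4-(benzyloxy)phenyl]-4-oxo-4H-pyran-2-yl}ethenone (pyranonylketene) | O=C=Cc1cc(=O)cc(-c2ccc(OCc3ccccc3)cc2)o1 | intermediate (not isolated)
23 | 4-{6-[4-(benzyloxy)phenyl]-4-oxo-4H-pyran-2-yl}-2-[(1R)-3-(tert-butyldimethylsilyloxy)-1-phenylpropyl]-3-(triisopropylsilyloxy)cyclobut-2-en-1-one (both C4 epimers) | O=C1C([C@H](CCO[Si](C)(C)C(C)(C)C)c2ccccc2)=C(O[Si](C(C)C)(C(C)C)C(C)C)C1c1cc(=O)cc(-c2ccc(OCc3ccccc3)cc2)o1 | intermediate (not isolated)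
24 | 4-{6-[4-(benzyloxy)phenyl]-4-oxo-4H-pyran-2-yl}-2-[(1R)-3-(tert-butyldimethylsilyloxy)-1-phenylpropyl]-3-(triisopropylsilyloxy)buta-1,3-dien-1-one | O=C=C([C@H](CCO[Si](C)(C)C(C)(C)C)c1ccccc1)C(O[Si](C(C)C)(C(C)C)C(C)C)=Cc1cc(=O)cc(-c2ccc(OCc3ccccc3)cc2)o1 | intermediate (not isolated)
25 | 2-[4-(benzyloxy)phenyl]-6-[(1R)-3-(tert-butyldimethylsilyloxy)-1-phenylpropyl]-7-(triisopropylsilyloxy)-4aH-chromene-4,5-dione (keto tautomer of 26) | O=C1C([C@H](CCO[Si](C)(C)C(C)(C)C)c3ccccc3)=C(O[Si](C(C)C)(C(C)C)C(C)C)C=C2OC(-c3ccc(OCc4ccccc4)cc3)=CC(=O)C12 | intermediate (not isolated)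
26 | 2-[4-(benzyloxy)phenyl]-6-[(1R)-3-(tert-butyldimethylsilyloxy)-1-phenylpropyl]-5-hydroxy-7-(triisopropylsilyloxy)-4H-chromen-4-one | CC(C)(C)[Si](C)(C)OCC[C@H](c1ccccc1)c1c(O[Si](C(C)C)(C(C)C)C(C)C)cc2oc(-c3ccc(OCc4ccccc4)cc3)cc(=O)c2c1O | intermediate
27 | 2-[4-(benzyloxy)phenyl]-5-hydroxy-6-[(1R)-3-hydroxy-1-phenylpropyl]-7-(triisopropylsilyloxy)-4H-chromen-4-one | OCC[C@H](c1ccccc1)c1c(O[Si](C(C)C)(C(C)C)C(C)C)cc2oc(-c3ccc(OCc4ccccc4)cc3)cc(=O)c2c1O | intermediate
28 | (3R)-3-{2-[4-(benzyloxy)phenyl]-5-hydroxy-4-oxo-7-(triisopropylsilyloxy)-4H-chromen-6-yl}-3-phenylpropanal | O=CC[C@H](c1ccccc1)c1c(O[Si](C(C)C)(C(C)C)C(C)C)cc2oc(-c3ccc(OCc4ccccc4)cc3)cc(=O)c2c1O | intermediate (not isolated)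
29 | (3R)-3-{2-[4-(benzyloxy)phenyl]-5-hydroxy-4-oxo-7-(triisopropylsilyloxy)-4H-chromen-6-yl}-3-phenylpropanoic acid | O=C(O)C[C@H](c1ccccc1)c1c(O[Si](C(C)C)(C(C)C)C(C)C)cc2oc(-c3ccc(OCc4ccccc4)cc3)cc(=O)c2c1O | intermediate
30 | (3R)-3-{2-[4-(benzyloxy)phenyl]-5,7-dihydroxy-4-oxo-4H-chromen-6-yl}-3-phenylpropanoic acid | O=C(O)C[C@H](c1ccccc1)c1c(O)cc2oc(-c3ccc(OCc4ccccc4)cc3)cc(=O)c2c1O | intermediate
31 | (3R)-3-[5,7-dihydroxy-2-(4-hydroxyphenyl)-4-oxo-4H-chromen-6-yl]-3-phenylpropanoic acid | O=C(O)C[C@H](c1ccccc1)c1c(O)cc2oc(-c3ccc(O)cc3)cc(=O)c2c1O | target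

**Step count and risks**

Total step count: 15. Longest linear sequence: 11 steps (steps 5–15, from benzaldehyde); the pyranone arm contributes steps 1–4.

Steps most likely to fail:

1. Step 11. The pyranone or flavone chromophores may absorb and react photochemically, or the ketene may dimerise or be trapped before it meets the alkyne, so that the cascade stalls short of ring closure. The fallback generates the same ketene without light and sets out from 9 and 21. Diazoketone 9 is rearranged with PhCO2Ag and Et3N in aqueous dioxane to {6-[4-(benzyloxy)phenyl]-4-oxo-4H-pyran-2-yl}acetic acid F1 (kept cold, since it can decarboxylate). 1-Chloro-N,N,2-trimethylprop-1-en-1-amine in CH2Cl2 at 0 °C converts it under neutral conditions into {6-[4-(benzyloxy)phenyl]-4-oxo-4H-pyran-2-yl}acetyl chloride F2. Slow addition of Et3N to F2 and 21 in CH2Cl2 dehydrochlorinates F2 to ketene 22, which is trapped as cyclobutenone 23, and heating in toluene at 80–110 °C completes the opening and closure and rejoins the route at 26.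

2. Step 10. Oxygen transfer to the hindered acetylide may be incomplete, the siloxyalkyne may hydrolyse on work-up, or base may isomerise the alkyne towards the allene and erode the propargylic centre. The fallback reaches the ynolate by sulfonate cleavage instead of acetylide oxidation and sets out from 18. Hydroxy(tosyloxy)iodobenzene (CHCl3, desiccant) converts 18 into [(3R)-5-(tert-butyldimethylsilyloxy)-3-phenylpent-1-yn-1-yl](phenyl)iodonium 4-methylbenzenesulfonate F3. CuOTf (cat.) in MeCN collapses this to (3R)-5-(tert-butyldimethylsilyloxy)-3-phenylpent-1-yn-1-yl 4-methylbenzenesulfonate F4. MeLi in THF at –78 °C attacks sulfur and releases lithium ynolate 20, which TIPSOTf silylates to rejoin the route at 21.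

3. Step 4. Diazomethane may undergo dipolar cycloaddition across the electron-poor C2=C3 bond of the pyranone in competition with acylation. The fallback installs the diazo group by diazo transfer and sets out from 7. Coupling with N,O-dimethylhydroxylamine hydrochloride (EDC·HCl, N-methylmorpholine, CH2Cl2) gives 6-[4-(benzyloxy)phenyl]-N-methoxy-N-methyl-4-oxo-4H-pyran-2-carboxamide F5, and MeMgBr (THF, –78 °C) gives 2-acetyl-6-[4-(benzyloxy)phenyl]-4H-pyran-4-one F6. Its lithium enolate (LiHMDS, –78 °C) is trifluoroacetylated with CF3CO2CH2CF3 to 1-{6-[4-(benzyloxy)phenyl]-4-oxo-4H-pyran-2-yl}-4,4,4-trifluorobutane-1,3-dione F7, which MsN3, Et3N and H2O in MeCN convert by detrifluoroacetylative diazo transfer, rejoining the route at 9.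

**Further compounds**

F1 | step 11 | {6-[4-(benzyloxy)phenyl]-4-oxo-4H-pyran-2-yl}acetic acid | O=C(O)Cc1cc(=O)cc(-c2ccc(OCc3ccccc3)cc2)o1
F2 | step 11 | {6-[4-(benzyloxy)phenyl]-4-oxo-4H-pyran-2-yl}acetyl chloride | O=C(Cl)Cc1cc(=O)cc(-c2ccc(OCc3ccccc3)cc2)o1
F3 | step 10 | [(3R)-5-(tert-butyldimethylsilyloxy)-3-phenylpent-1-yn-1-yl](phenyl)iodonium 4-methylbenzenesulfonate | CC(C)(C)[Si](C)(C)OCC[C@H](c1ccccc1)C#C[I+]c1ccccc1.Cc1ccc(S(=O)(=O)[O-])cc1
F4 | step 10 | (3R)-5-(tert-butyldimethylsilyloxy)-3-phenylpent-1-yn-1-yl 4-methylbenzenesulfonate | CC(C)(C)[Si](C)(C)OCC[C@H](c1ccccc1)C#COS(=O)(=O)c1ccc(C)cc1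
F5 | step 4 | 6-[4-(benzyloxy)phenyl]-N-methoxy-N-methyl-4-oxo-4H-pyran-2-carboxamide | CON(C)C(=O)c1cc(=O)cc(-c2ccc(OCc3ccccc3)cc2)o1
F6 | step 4 | 2-acetyl-6-[4-(benzyloxy)phenyl]-4H-pyran-4-one | CC(=O)c1cc(=O)cc(-c2ccc(OCc3ccccc3)cc2)o1
F7 | step 4 | 1-{6-[4-(benzyloxy)phenyl]-4-oxo-4H-pyran-2-yl}-4,4,4-trifluorobutane-1,3-dione | O=C(CC(=O)C(F)(F)F)c1cc(=O)cc(-c2ccc(OCc3ccccc3)cc2)o1
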